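Start from the leftover in the north run: by 6.00 min, 28.0 mM of D and G had gone in, yet L and X together read 2.64 mM.

| setting | north | flask |
|---|---|---|
| D | 40 mM (fed, over 30 min) | 20 mM (fed, over 30 min) |
| G | 20 mM | 20.0 mM |
| remark | run made earlier |  |
| time |  | 30 min |

north run (percent of the D and G together charged)

| time / min | L / % | X / % |
|---|---|---|
| 1.33 | 1.5 | 0.1 |
| 2.50 | 2.5 | 0 |
| 4.00 | 3.4 | 0.2 |
| 5.00 | 3.2 | 0.6 |
| 6.00 | 3.9 | 0.5 |

(standard deviation of a reading: 0.3 percentage points)

- the numbers in the tables scatter by 0.3 percentage points (one standard deviation)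
- percentages count the whole charge, also what has not yet gone in

- L present at 30 min, in percent of the D and G together charged
- X present at 30 min, in percent of the D and G together charged
- Z present at 30 min, in percent of the D and G together charged

How much of what goes in lands on L's side? Call the share of the D and G gone in that stands as L or X the branch share φ, a selectivity, read here as 9.43 %. I take it as a floor: Z went unread, and some of what went in may still be D or G.

Does halving the feed move φ? The feed falls from 1.33 mM/min to 0.667 mM/min, but if L and whatever takes the leftover both draw on one pool at first order, the ratio of their rates ignores the feed.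

So what can Z be? Your flask has its whole charge in by 30 min. If Z comes through L, my reckoning puts L, X and Z together at φ of the charge, 3.77 mM, or above, with Z a part of that.

The forecast gives L 3 %, X 2 % and Z 30 %, more for Z than my floor of 9.43 % for all three, with L “drained to something unseen, presumably Z”.

The flask gives L 6.43 %, X 2.07 % and Z 4.93 %.

    D ⇌ G (K = 2.00, k = 0.0330 /s)
    D → L (k = 0.00200 /s)
    G → Q (k = 0.00710 /s)
    G ⇌ E (K = 0.0560, k = 3.30 × 10⁻⁴ /s)
    E → J (k = 3.20 × 10⁻⁴ /s)
    L → Z (k = 5.00 × 10⁻⁴ /s)
    L ⇌ X (K = 0.940, k = 2.60 × 10⁻⁴ /s)

In the flask, L, X and Z add up to 13.4 %, above the floor φ read from the north run, while Q, a species absent from the readings, holds 80.6 %. At 30.0 min, G goes to Q 4.96 times as fast as D goes to L.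

Read the same flask at 2.0 h: φ again gives a floor of 9.43 % for the three together. The computed L, X and Z add up to 14.2 %, with Z now 11.5 % and Q 85.6 %.

The readings come from a simulation for an exercise, noise included.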